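**Retrosynthetic overview**
1. Target ⇐ its hexabenzyl ether by global hydrogenolysis; the dihydrofuran ring is the only ring made, in the penultimate step, on the intact resorcinol core.
2. Dihydrofuran ring ⇐ C2–C3 and then O1–C2 bonds by a new enantioselective [4+1] annulation of an ortho-quinone methide with a chiral sulfonium benzylide.
3. Quinone methide precursor (ortho-hydroxybenzhydryl sulfone) ⇐ diarylmethanol ⇐ Grignard addition of the 3,5-dioxygenated aryl to a 2-hydroxy-6-benzyloxybenzaldehyde.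
4. That aldehyde ⇐ chelation-controlled mono-debenzylation ⇐ ortho-lithiation/formylation of tribenzyl dihydroresveratrol.
5. Sulfonium salt ⇐ 2,4-bis(benzyloxy)benzyl alcohol + (1R,4R,5R)-isothiocineole.

Assumption: the (1R,4R,5R)-enantiomer of isothiocineole is taken to deliver the (2S,3S) series; if the mirror-image product forms, the equally available (1S,4S,5S)-sulfide is used with no other change.

**Step 1**
Reactants: 1 dihydroresveratrol (5-[2-(4-hydroxyphenyl)ethyl]benzene-1,3-diol)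
Product: 2 1,3-bis(benzyloxy)-5-{2-[4-(benzyloxy)phenyl]ethyl}benzene
Conditions: BnBr (3.6 equiv), K2CO3 (4.5 equiv), DMF, 60 °C
Reagents that add atoms: benzyl bromide, BrCc1ccccc1
Why: Williamson ether synthesis, in which the carbonate-generated phenoxides displace bromide from the primary benzylic halide by SN2 and nothing else in 1 is base- or electrophile-sensitive.

**Step 2**
Reactants: 2 1,3-bis(benzyloxy)-5-{2-[4-(benzyloxy)phenyl]ethyl}benzene
Product: 4 2,6-bis(benzyloxy)-4-{2-[4-(benzyloxy)phenyl]ethyl}benzaldehyde, via aryllithium 3 (not isolated)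
Conditions: n-BuLi (1.2 equiv), TMEDA, THF, 0 °C, 2 h; DMF (3 equiv), 0 °C to rt; then H2O
Reagents that add atoms: N,N-dimethylformamide, CN(C)C=O
Why: Directed ortho-metalation followed by formylation, because the ring C–H flanked by two benzyloxy groups is the most acidic and doubly lithium-coordinating site, and the aryllithium adds to DMF to give a hemiaminal salt that releases the aldehyde on quench.

**Step 3**
Reactants: 4 2,6-bis(benzyloxy)-4-{2-[4-(benzyloxy)phenyl]ethyl}benzaldehyde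
Product: 5 2-(benzyloxy)-4-{2-[4-(benzyloxy)phenyl]ethyl}-6-hydroxybenzaldehyde
Conditions: MgBr2·OEt2 (3 equiv), PhMe/Et2O 5:1, 80 °C; then H2O
Reagents that add atoms: none
Why: Chelation-controlled Lewis-acid ether cleavage, in which magnesium bridging the formyl oxygen and one ortho ether oxygen activates only that O–CH2Ph bond to SN2 attack by bromide, and the resulting magnesium phenoxide chelate turns the carbonyl away from the second ortho ether so that it and the remote benzyl ether survive.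

**Step 4**
Reactants: 5 2-(benzyloxy)-4-{2-[4-(benzyloxy)phenyl]ethyl}-6-hydroxybenzaldehyde; 6 1,3-bis(benzyloxy)-5-bromobenzene
Product: 8 rac-3-(benzyloxy)-2-{[3,5-bis(benzyloxy)phenyl](hydroxy)methyl}-5-{2-[4-(benzyloxy)phenyl]ethyl}phenol, via Grignard reagent 7 (not isolated)
Conditions: 6, Mg, cat. I2, THF, 50 °C; then 5 added to 7 (2.3 equiv), THF, 0 °C to rt; then H2O
Reagents that add atoms: none
Why: Grignard 1,2-addition, in which the first equivalent of 7 forms the magnesium phenoxide that chelates and activates the formyl group for the second, and the carbinol centre is left racemic on purpose because it becomes sp2 at the quinone methide stage.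

**Step 5**
Reactants: 8 rac-3-(benzyloxy)-2-{[3,5-bis(benzyloxy)phenyl](hydroxy)methyl}-5-{2-[4-(benzyloxy)phenyl]ethyl}phenol
Product: 9 rac-3-(benzyloxy)-2-{[3,5-bis(benzyloxy)phenyl](4-methylbenzenesulfonyl)methyl}-5-{2-[4-(benzyloxy)phenyl]ethyl}phenol
Conditions: p-TolSO2H (1.5 equiv), CH2Cl2, rt
Reagents that add atoms: p-toluenesulfinic acid, Cc1ccc(cc1)S(=O)O
Why: SN1-type substitution through the ortho-quinone methide/diarylmethyl cation, since the doubly activated ortho-hydroxybenzhydrol ionises under the mildly acidic sulfinic acid and is captured at sulfur to give the stable sulfone, whose racemic centre is erased again in step 8.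

**Step 6**
Reactants: 10 2,4-bis(benzyloxy)benzaldehyde
Product: 11 [2,4-bis(benzyloxy)phenyl]methanol
Conditions: NaBH4, MeOH/THF, 0 °C
Reagents that add atoms: none
Why: Borohydride reduction of an aromatic aldehyde to the primary benzylic alcohol, to which aryl benzyl ethers are inert.

**Step 7**
Reactants: 11 [2,4-bis(benzyloxy)phenyl]methanol; 12 (1R,4R,5R)-4,7,7-trimethyl-6-thiabicyclo[3.2.1]octane (isothiocineole)
Product: 13 (1R,4R,5R,6R)-6-{[2,4-bis(benzyloxy)phenyl]methyl}-4,7,7-trimethyl-6-thiabicyclo[3.2.1]octan-6-ium tetrafluoroborate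
Conditions: HBF4·OEt2 (1.1 equiv), 12 (1.5 equiv), Et2O, 0 °C to rt; salt filtered off and used cold
Reagents that add atoms: tetrafluoroboric acid (as its diethyl ether complex), [H+].F[B-](F)(F)F
Why: SN1 S-alkylation, in which the acid ionises the electron-rich benzylic alcohol and the cation is captured by the exposed exo lone pair of the rigid bicyclic sulfide, giving one sulfonium diastereomer (R at sulfur) that precipitates with the non-nucleophilic counterion.

**Step 8**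
Reactants: 9 rac-3-(benzyloxy)-2-{[3,5-bis(benzyloxy)phenyl](4-methylbenzenesulfonyl)methyl}-5-{2-[4-(benzyloxy)phenyl]ethyl}phenol; 13 (1R,4R,5R,6R)-6-{[2,4-bis(benzyloxy)phenyl]methyl}-4,7,7-trimethyl-6-thiabicyclo[3.2.1]octan-6-ium tetrafluoroborate
Product: 17 (2S,3S)-4-(benzyloxy)-2-[2,4-bis(benzyloxy)phenyl]-3-[3,5-bis(benzyloxy)phenyl]-6-{2-[4-(benzyloxy)phenyl]ethyl}-2,3-dihydro-1-benzofuran, via o-quinone methide 14 (not isolated), via sulfonium ylide 15 (not isolated), via betaine 16 (not isolated)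
Conditions: Cs2CO3 (3 equiv), 13 (1.3 equiv), MeCN/CH2Cl2 1:1, −20 °C to rt; 9 added slowly
Reagents that add atoms: none
Why: Proposed new method: an enantioselective formal [4+1] annulation in which Cs2CO3 turns sulfone 9 into ortho-quinone methide 14 (E1cB loss of sulfinate) and salt 13 into the semi-stabilised aryl ylide 15; the ylide carbon, one face shielded by the bicyclic sulfide and its conformation fixed by the gem-dimethyl group, adds 1,4 to the exocyclic carbon of 14 to give the re-aromatised anti-betaine 16 and so sets C3 as S, and the phenoxide then displaces the sulfide in a 5-exo-tet SN2 closure with inversion, setting C2 as S and the trans relationship; the closest known reaction types are the sulfonium-ylide epoxidation, aziridination and cyclopropanation mediated by this chiral sulfide and the [4+1] annulation of ortho-quinone methides with carbonyl-stabilised sulfur ylides.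

**Step 9**
Reactants: 17 (2S,3S)-4-(benzyloxy)-2-[2,4-bis(benzyloxy)phenyl]-3-[3,5-bis(benzyloxy)phenyl]-6-{2-[4-(benzyloxy)phenyl]ethyl}-2,3-dihydro-1-benzofuran
Product: 18 (2S,3S)-2-(2,4-dihydroxyphenyl)-3-(3,5-dihydroxyphenyl)-6-[2-(4-hydroxyphenyl)ethyl]-2,3-dihydro-1-benzofuran-4-ol
Conditions: H2 (1 atm), 10% Pd/C, EtOAc/MeOH 1:1, rt; stopped at full debenzylation
Reagents that add atoms: none
Why: Heterogeneous catalytic hydrogenolysis of the six aryl benzyl ethers, which cleave much faster than the cyclic C2–O benzylic bond under 1 atm at room temperature, and neither stereocentre is touched.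

**Compound list**
1 | dihydroresveratrol, 5-[2-(4-hydroxyphenyl)ethyl]benzene-1,3-diol | Oc1ccc(CCc2cc(O)cc(O)c2)cc1 | starting material
2 | 1,3-bis(benzyloxy)-5-{2-[4-(benzyloxy)phenyl]ethyl}benzene | C(c1ccccc1)Oc1ccc(CCc2cc(OCc3ccccc3)cc(OCc3ccccc3)c2)cc1 | intermediate
3 | {2,6-bis(benzyloxy)-4-{2-[4-(benzyloxy)phenyl]ethyl}phenyl}lithium | C(c1ccccc1)Oc1ccc(CCc2cc(OCc3ccccc3)c([Li])c(OCc3ccccc3)c2)cc1 | intermediate
4 | 2,6-bis(benzyloxy)-4-{2-[4-(benzyloxy)phenyl]ethyl}benzaldehyde | C(c1ccccc1)Oc1ccc(CCc2cc(OCc3ccccc3)c(C=O)c(OCc3ccccc3)c2)cc1 | intermediate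
5 | 2-(benzyloxy)-4-{2-[4-(benzyloxy)phenyl]ethyl}-6-hydroxybenzaldehyde | C(c1ccccc1)Oc1ccc(CCc2cc(O)c(C=O)c(OCc3ccccc3)c2)cc1 | intermediate
6 | 1,3-bis(benzyloxy)-5-bromobenzene | Brc1cc(OCc2ccccc2)cc(OCc2ccccc2)c1 | starting material
7 | [3,5-bis(benzyloxy)phenyl]magnesium bromide | Br[Mg]c1cc(OCc2ccccc2)cc(OCc2ccccc2)c1 | intermediate
8 | rac-3-(benzyloxy)-2-{[3,5-bis(benzyloxy)phenyl](hydroxy)methyl}-5-{2-[4-(benzyloxy)phenyl]ethyl}phenol (racemic carbinol centre) | C(c1ccccc1)Oc1ccc(CCc2cc(O)c(C(O)c3cc(OCc4ccccc4)cc(OCc4ccccc4)c3)c(OCc3ccccc3)c2)cc1 | intermediate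
9 | rac-3-(benzyloxy)-2-{[3,5-bis(benzyloxy)phenyl](4-methylbenzenesulfonyl)methyl}-5-{2-[4-(benzyloxy)phenyl]ethyl}phenol (racemic) | C(c1ccccc1)Oc1ccc(CCc2cc(O)c(C(c3cc(OCc4ccccc4)cc(OCc4ccccc4)c3)S(=O)(=O)c3ccc(C)cc3)c(OCc3ccccc3)c2)cc1 | intermediate
10 | 2,4-bis(benzyloxy)benzaldehyde | O=Cc1ccc(OCc2ccccc2)cc1OCc1ccccc1 | starting material
11 | [2,4-bis(benzyloxy)phenyl]methanol | OCc1ccc(OCc2ccccc2)cc1OCc1ccccc1 | intermediate
12 | (1R,4R,5R)-4,7,7-trimethyl-6-thiabicyclo[3.2.1]octane (isothiocineole) | C[C@@H]1CC[C@@H]2C[C@H]1SC2(C)C | starting material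
13 | (1R,4R,5R,6R)-6-{[2,4-bis(benzyloxy)phenyl]methyl}-4,7,7-trimethyl-6-thiabicyclo[3.2.1]octan-6-ium tetrafluoroborate | C[C@@H]1CC[C@@H]2C[C@H]1[S@@+](Cc1ccc(OCc3ccccc3)cc1OCc1ccccc1)C2(C)C.F[B-](F)(F)F | intermediate
14 | 3-(benzyloxy)-5-{2-[4-(benzyloxy)phenyl]ethyl}-2-{[3,5-bis(benzyloxy)phenyl]methylidene}cyclohexa-3,5-dien-1-one (ortho-quinone methide; exocyclic alkene geometry not fixed) | O=C1C=C(CCc2ccc(OCc3ccccc3)cc2)C=C(OCc2ccccc2)C1=Cc1cc(OCc2ccccc2)cc(OCc2ccccc2)c1 | intermediate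
15 | [2,4-bis(benzyloxy)phenyl][(1R,4R,5R,6R)-4,7,7-trimethyl-6-thiabicyclo[3.2.1]octan-6-ium-6-yl]methanide (sulfonium ylide) | C[C@@H]1CC[C@@H]2C[C@H]1[S@@+]([CH-]c1ccc(OCc3ccccc3)cc1OCc1ccccc1)C2(C)C | intermediate
16 | (1R,4R,5R,6S)-6-{(1R,2S)-1-[2,4-bis(benzyloxy)phenyl]-2-[3,5-bis(benzyloxy)phenyl]-2-[2-(benzyloxy)-4-{2-[4-(benzyloxy)phenyl]ethyl}-6-oxidophenyl]ethyl}-4,7,7-trimethyl-6-thiabicyclo[3.2.1]octan-6-ium (anti-betaine, inner salt; sulfur geometry as in 13) | C[C@@H]1CC[C@@H]2C[C@H]1[S@@+]([C@@H](c1ccc(OCc3ccccc3)cc1OCc1ccccc1)[C@@H](c1cc(OCc3ccccc3)cc(OCc3ccccc3)c1)c1c([O-])cc(CCc3ccc(OCc4ccccc4)cc3)cc1OCc1ccccc1)C2(C)C | intermediate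
17 | (2S,3S)-4-(benzyloxy)-2-[2,4-bis(benzyloxy)phenyl]-3-[3,5-bis(benzyloxy)phenyl]-6-{2-[4-(benzyloxy)phenyl]ethyl}-2,3-dihydro-1-benzofuran (trans) | C(c1ccccc1)Oc1ccc(CCc2cc(OCc4ccccc4)c3c(c2)O[C@H](c2ccc(OCc4ccccc4)cc2OCc2ccccc2)[C@H]3c2cc(OCc3ccccc3)cc(OCc3ccccc3)c2)cc1 | intermediate
18 | (2S,3S)-2-(2,4-dihydroxyphenyl)-3-(3,5-dihydroxyphenyl)-6-[2-(4-hydroxyphenyl)ethyl]-2,3-dihydro-1-benzofuran-4-ol (CNP0329616.1, trans) | Oc1ccc(CCc2cc(O)c3c(c2)O[C@H](c2ccc(O)cc2O)[C@H]3c2cc(O)cc(O)c2)cc1 | target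

**Step count and risks**
Total steps: 9. Longest linear sequence: 7 (steps 1, 2, 3, 4, 5, 8, 9); steps 6 and 7 make the sulfonium salt.

Step 2 (ortho-lithiation beside three benzyl ethers). The risk is lithiation at an O–CH2Ph position, with [1,2]-Wittig rearrangement, or on the distal ring. The fallback sets out from 1 and comes back at 4, and moves the lithiation onto acetal-protected material. MOMCl and i-Pr2NEt in CH2Cl2 give 1,3-bis(methoxymethoxy)-5-{2-[4-(methoxymethoxy)phenyl]ethyl}benzene F1. n-BuLi/TMEDA in THF at 0 °C followed by DMF gives 2,6-bis(methoxymethoxy)-4-{2-[4-(methoxymethoxy)phenyl]ethyl}benzaldehyde F2. HCl in MeOH at 50 °C gives 2,6-dihydroxy-4-[2-(4-hydroxyphenyl)ethyl]benzaldehyde F3. BnBr and K2CO3 in DMF then give 4.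

Step 8 (the proposed new annulation). The risks are: (a) benzyl transfer from 13 to the phenoxide of 9; (b) partial SN1 loss of the sulfide from the electron-rich benzylic sulfonium, which would turn the minor syn-betaine into the enantiomer instead of the separable cis isomer and erode ee; (c) a low anti/syn ratio in the addition. The fallback uses known chemistry (Mitsunobu etherification, Grignard addition, oxidation, and an enantioselective dirhodium donor/donor-carbene C–H insertion followed by acid epimerisation); it sets out from 5, also uses 11 and 7, and comes back at 17.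
- Phenol 5 and alcohol 11 with PPh3 and DIAD in THF give 2-(benzyloxy)-6-{[2,4-bis(benzyloxy)phenyl]methoxy}-4-{2-[4-(benzyloxy)phenyl]ethyl}benzaldehyde F4.
- Grignard reagent 7 in THF gives the racemic diarylmethanol F5.
- Dess–Martin periodinane gives the diaryl ketone F6.
- Anhydrous N2H4 in n-BuOH at 120 °C gives the ketone hydrazone F7 (forcing conditions because the ketone is di-ortho-substituted).
- MnO2 in CH2Cl2 gives the diaryldiazomethane F8.
- F8 is treated at once with Rh2(PTAD)4, dirhodium tetrakis[(1-adamantyl)(N-phthalimido)acetate], as whichever enantiomer delivers 3S. The carbene inserts into the more hydridic C–H bond of the 2,4-dialkoxybenzyl ether in preference to the plain benzyl ether and gives the cis-(2R,3S)-2,3-diaryl-2,3-dihydrobenzofuran F9.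
- BF3·OEt2 in CH2Cl2 at 0 °C epimerises C2 alone, through the ring-opened 2,4-dialkoxybenzylic cation, to the more stable trans isomer 17.

Step 9 (global hydrogenolysis). The risk is reductive opening of the cyclic benzylic C2–O bond once the 2-aryl group carries free ortho/para hydroxyls. The fallback sets out from 17 and comes back at 18, and replaces hydrogenation by Lewis-acid debenzylation: BCl3 (12 equiv) with pentamethylbenzene as benzyl-cation scavenger in CH2Cl2 at −78 °C. Any reversible opening at C2 recloses to the favoured trans isomer without touching C3. No new compound is made on this way, F0.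

**Further compounds**
F1 | step 2 | 1,3-bis(methoxymethoxy)-5-{2-[4-(methoxymethoxy)phenyl]ethyl}benzene | COCOc1ccc(CCc2cc(OCOC)cc(OCOC)c2)cc1
F2 | step 2 | 2,6-bis(methoxymethoxy)-4-{2-[4-(methoxymethoxy)phenyl]ethyl}benzaldehyde | COCOc1ccc(CCc2cc(OCOC)c(C=O)c(OCOC)c2)cc1
F3 | step 2 | 2,6-dihydroxy-4-[2-(4-hydroxyphenyl)ethyl]benzaldehyde | Oc1ccc(CCc2cc(O)c(C=O)c(O)c2)cc1
F4 | step 8 | 2-(benzyloxy)-6-{[2,4-bis(benzyloxy)phenyl]methoxy}-4-{2-[4-(benzyloxy)phenyl]ethyl}benzaldehyde | C(c1ccccc1)Oc1ccc(CCc2cc(OCc3ccc(OCc4ccccc4)cc3OCc3ccccc3)c(C=O)c(OCc3ccccc3)c2)cc1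
F5 | step 8 | rac-{2-(benzyloxy)-6-{[2,4-bis(benzyloxy)phenyl]methoxy}-4-{2-[4-(benzyloxy)phenyl]ethyl}phenyl}[3,5-bis(benzyloxy)phenyl]methanol | C(c1ccccc1)Oc1ccc(CCc2cc(OCc3ccc(OCc4ccccc4)cc3OCc3ccccc3)c(C(O)c3cc(OCc4ccccc4)cc(OCc4ccccc4)c3)c(OCc3ccccc3)c2)cc1
F6 | step 8 | {2-(benzyloxy)-6-{[2,4-bis(benzyloxy)phenyl]methoxy}-4-{2-[4-(benzyloxy)phenyl]ethyl}phenyl}[3,5-bis(benzyloxy)phenyl]methanone | C(c1ccccc1)Oc1ccc(CCc2cc(OCc3ccc(OCc4ccccc4)cc3OCc3ccccc3)c(C(=O)c3cc(OCc4ccccc4)cc(OCc4ccccc4)c3)c(OCc3ccccc3)c2)cc1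
F7 | step 8 | hydrazone of the methanone F6 (C=N geometry not fixed) | C(c1ccccc1)Oc1ccc(CCc2cc(OCc3ccc(OCc4ccccc4)cc3OCc3ccccc3)c(C(=NN)c3cc(OCc4ccccc4)cc(OCc4ccccc4)c3)c(OCc3ccccc3)c2)cc1
F8 | step 8 | 1-(benzyloxy)-3-{[2,4-bis(benzyloxy)phenyl]methoxy}-5-{2-[4-(benzyloxy)phenyl]ethyl}-2-{[3,5-bis(benzyloxy)phenyl](diazo)methyl}benzene | C(c1ccccc1)Oc1ccc(CCc2cc(OCc3ccc(OCc4ccccc4)cc3OCc3ccccc3)c(C(=[N+]=[N-])c3cc(OCc4ccccc4)cc(OCc4ccccc4)c3)c(OCc3ccccc3)c2)cc1
F9 | step 8 | (2R,3S)-4-(benzyloxy)-2-[2,4-bis(benzyloxy)phenyl]-3-[3,5-bis(benzyloxy)phenyl]-6-{2-[4-(benzyloxy)phenyl]ethyl}-2,3-dihydro-1-benzofuran (cis) | C(c1ccccc1)Oc1ccc(CCc2cc(OCc4ccccc4)c3c(c2)O[C@@H](c2ccc(OCc4ccccc4)cc2OCc2ccccc2)[C@H]3c2cc(OCc3ccccc3)cc(OCc3ccccc3)c2)cc1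
F0 | step 9 | none | none
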